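Read this flask at 25 min, and before any run ask what its equilibrium permits.

J 1.0 mM (fed, over 2.5 s); E 0.500 equiv; D 20 mol%; time 25 min; the fed solution adds 0.25 times the starting volume

    J + E + D ⇌ J.E + D, rate k1*[J]*[E]*[D] forward; the back reaction follows from the equilibrium constant (K1 = 4470 M⁻¹, k1 = 8.84 × 10⁵ M⁻² s⁻¹)
    2 D ⇌ D2, settled at all times (K2 = 6200 M⁻¹)

- at 25 min, what has stopped the reaction, if anything has (E has run out first / forward and back rates have come level / all of J has reacted / it is still moving / no working catalyst is left)
- how much of the J has reacted by 25 min
- how much J.E there is at 25 min, in percent of the J charged

- two of one species on the left: rate k times its square, two consumed each time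
- charges are per starting volume, the dose included; the dosed solution carries all of it
- the reaction counts as stopped when no species that holds the J changes by six tenths of a point or more over the second half of the time
- run time (flask): 25 min

Start from the finished dose, which brings the volume to 1.25 times the start, and take [J] as 0.800 mM and [E] as 0.400 mM in that volume, counted as if none had reacted. E is the limiting reagent, and its charge allows J.E up to 50.0% of the J charged. Now solve two extreme versions of the flask, with K the equilibrium constant of the first step, 4470 M⁻¹, so that J.E over free E equals K[J]. Hold [J] at 0.800 mM and this ratio puts 39.1% of the J into J.E; hold it instead at 0.400 mM, where complete use of E would leave it, and the ratio gives 32.1%. At balance [J] stands between these two values, so the share at balance lies between these two shares. Find it from the balance extent, the amount x of J.E in the final volume at which x equals K times ([J] − x) times ([E] − x), with the starting values above: the quadratic gives 0.280 mM, which is 35.0% of the J, less than the cap. D stands on both sides of the step, so x contains no term for D or D2. Then check the pace: the half-life of J by the forward rate, the way back not counted and the other concentrations as charged, is 0.13 min, far shorter than 25 min, so expect this flask to have reached x when it is read.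

The forecast says forward and back rates have come level, with conversion 35% (from 34% to 36%) and J.E 35%, reasoning “so the system is fully at equilibrium”. The simulation of this flask gives forward and back rates have come level, with conversion 35.0% and J.E 35.0%.

Put x back into this flask: it leaves 65.0% of the J and 30.0% of the E, and at 25.0 min this flask holds 65.0% of its J and 30.1% of its E, with J.E already 35.0% at 5.00 min. Now raise E to 0.850 equiv in a neighbour flask, so that [E] starts at 0.680 mM: the same quadratic gives 0.426 mM, or 53.2% of the J. That neighbour flask ends with J.E at 53.2%, more than its J at 46.8%, and with 37% of its E left.

(Its constants were drawn at random within sensible limits; no experiment stands behind them.)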